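**Retrosynthetic overview**

1. The furanone ring (O1, C2, C3, C4, C5) is opened at C2–C3: the tetronic acid comes from a (4Z,5E)-4-ethylidene-5-alkylidene-1,3-dioxolan-2-one by an O-to-C carboxyl shift. The enabling feature is that C2 is a carbonic acid carbon held between the enol oxygen O1 (on C5) and the enolic carbon C3, while the second enol oxygen (the 4-OH) sits on the neighbouring ring carbon C4, so O1 and O4 can first carry C2 together as a five-membered cyclic carbonate.
2. The dioxolanone comes from the (E)-enol tert-butyl carbonate of a 1-propynyl ketone (gold-catalysed 5-exo-dig closure, loss of 2-methylpropene). The contra-thermodynamic E geometry of C5=C6 comes from kinetic E(O)-enolisation of that ynone, whose alkyne is also the masked C3–C4 enol.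
3. The ynone comes from a Weinreb amide and propynylmagnesium bromide. The chain is joined by a Negishi sp3–sp2 coupling at the methylidene carbon, between an alkylzinc from (S)-citronellic acid (source of the stereocentre) and an enol triflate.
4. The enol triflate fragment comes from 6-methylhept-5-en-2-one: kinetic enol triflate, E-selective SeO2 oxidation, bromide, alkylation of the 3-acetylfuran enolate, dioxolane protection of the furyl ketone.
5. Order of ring formation: furan (bought), dioxolane (protecting ring, step 5), dioxolanone (temporary ring), then furanone last; the last two both form in step 12.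

Key step: step 12

Remark on the chemistry: the exocyclic C5=C6 bond is read as E (side chain trans to O1, cis to the carbon bearing the 4-OH), expected to be the less stable isomer, and the methyl-bearing centre as S; ring locants are O1, C2 (C=O), C3 (C–Me), C4 (C–OH), C5, with C6 the exocyclic CH.

**Route**

Step 1
Reactants: 1 6-methylhept-5-en-2-one
Product: 3 6-methylhepta-1,5-dien-2-yl trifluoromethanesulfonate, via lithium enolate 2 (not isolated)
Conditions: LiN(i-Pr)2, THF, −78 °C; then PhNTf2, −78 → 0 °C
Reagents that add atoms: N-phenylbis(trifluoromethanesulfonimide), O=S(=O)(N(c1ccccc1)S(=O)(=O)C(F)(F)F)C(F)(F)F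
Why: kinetic deprotonation at the methyl group and O-sulfonylation of the terminal enolate (enol triflate formation) should give the alkenyl triflate that later becomes the methylidene carbon of the chain.

Step 2
Reactants: 3 6-methylhepta-1,5-dien-2-yl trifluoromethanesulfonate
Product: 4 (5E)-7-hydroxy-6-methylhepta-1,5-dien-2-yl trifluoromethanesulfonate
Conditions: SeO2 (cat.), t-BuOOH, CH2Cl2, rt
Reagents that add atoms: tert-butyl hydroperoxide, CC(C)(C)OO
Why: selenium dioxide allylic oxidation (ene reaction then [2,3]-sigmatropic shift) should attack the electron-rich trisubstituted alkene at its E-methyl group, which fixes the E geometry of the chain alkene, while the electron-poor enol triflate stays untouched.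

Step 3
Reactants: 4 (5E)-7-hydroxy-6-methylhepta-1,5-dien-2-yl trifluoromethanesulfonate
Product: 5 (5E)-7-bromo-6-methylhepta-1,5-dien-2-yl trifluoromethanesulfonate
Conditions: CBr4, PPh3, CH2Cl2, 0 °C
Reagents that add atoms: carbon tetrabromide, BrC(Br)(Br)Br
Why: the Appel reaction displaces the activated primary allylic oxygen by bromide in an SN2 step, so the E alkene is not touched.

Step 4
Reactants: 5 (5E)-7-bromo-6-methylhepta-1,5-dien-2-yl trifluoromethanesulfonate; 6 3-acetylfuran
Product: 8 (5E)-9-(furan-3-yl)-6-methyl-9-oxonona-1,5-dien-2-yl trifluoromethanesulfonate, via lithium enolate 7 (not isolated)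
Conditions: LiN(i-Pr)2, THF, −78 °C (6 in excess); then 5, DMPU, −78 → −20 °C
Reagents that add atoms: none
Why: enolate alkylation, in which the lithium enolate of the methyl ketone attacks the primary allylic bromide by SN2, the excess of enolate limiting double alkylation and the alkenyl triflate being inert at low temperature.

Step 5
Reactants: 8 (5E)-9-(furan-3-yl)-6-methyl-9-oxonona-1,5-dien-2-yl trifluoromethanesulfonate
Product: 9 (5E)-8-[2-(furan-3-yl)-1,3-dioxolan-2-yl]-6-methylocta-1,5-dien-2-yl trifluoromethanesulfonate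
Conditions: (Me3SiOCH2)2, Me3SiOTf (cat.), CH2Cl2, −78 → −20 °C
Reagents that add atoms: 1,2-bis(trimethylsilyloxy)ethane, C[Si](C)(C)OCCO[Si](C)(C)C
Why: acetalisation with the bis-silyl ether of ethylene glycol under silyl triflate catalysis (driven by disiloxane formation) masks the furyl ketone, whose α-CH2 would otherwise compete in the enolisation of step 11.

Step 6
Reactants: 10 (S)-citronellic acid [(3S)-3,7-dimethyloct-6-enoic acid]
Product: 12 (3S)-N-methoxy-N,3,7-trimethyloct-6-enamide, via acyl imidazolide 11 (not isolated)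
Conditions: 1,1'-carbonyldiimidazole, CH2Cl2, rt; then MeNH(OMe)·HCl, rt
Reagents that add atoms: N,O-dimethylhydroxylamine hydrochloride, CNOC.Cl
Why: Weinreb amide formation through the acyl imidazolide is mild, and the stereocentre is β to the carbonyl group and cannot epimerise.

Step 7
Reactants: 12 (3S)-N-methoxy-N,3,7-trimethyloct-6-enamide
Product: 14 (3S)-6-hydroxy-N-methoxy-N,3-dimethylhexanamide, via aldehyde 13 (not isolated)
Conditions: O3, CH2Cl2–MeOH, −78 °C; then NaBH4, −78 → 0 °C
Reagents that add atoms: ozone, [O-][O+]=O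
Why: ozonolysis with reductive work-up cleaves the only alkene and reduces the aldehyde and the peroxidic fragments, the Weinreb amide being inert to NaBH4 at 0 °C.

Step 8
Reactants: 14 (3S)-6-hydroxy-N-methoxy-N,3-dimethylhexanamide
Product: 15 (3S)-6-iodo-N-methoxy-N,3-dimethylhexanamide
Conditions: I2, PPh3, imidazole, CH2Cl2, 0 °C → rt
Reagents that add atoms: iodine, II
Why: Appel-type iodination converts the primary alcohol into the iodide by SN2 under neutral conditions that the amide tolerates.

Step 9
Reactants: 15 (3S)-6-iodo-N-methoxy-N,3-dimethylhexanamide; 9 (5E)-8-[2-(furan-3-yl)-1,3-dioxolan-2-yl]-6-methylocta-1,5-dien-2-yl trifluoromethanesulfonate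
Product: 17 (3S,10E)-13-[2-(furan-3-yl)-1,3-dioxolan-2-yl]-N-methoxy-N,3,11-trimethyl-7-methylidenetridec-10-enamide, via alkylzinc iodide 16 (not isolated)
Conditions: Zn dust, LiCl, THF, 40 °C; then 9, Pd(dppf)Cl2 (5 mol %), THF–NMP, 50 °C
Reagents that add atoms: none
Why: Negishi coupling, in which LiCl-assisted zinc insertion gives a primary alkylzinc iodide that couples with the alkenyl triflate under palladium catalysis to set the 1,1-disubstituted alkene, with amide, acetal and furan inert to the organozinc.

Step 10
Reactants: 17 (3S,10E)-13-[2-(furan-3-yl)-1,3-dioxolan-2-yl]-N-methoxy-N,3,11-trimethyl-7-methylidenetridec-10-enamide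
Product: 19 (6S,13E)-16-[2-(furan-3-yl)-1,3-dioxolan-2-yl]-6,14-dimethyl-10-methylidenehexadec-13-en-2-yn-4-one, via magnesium chelate 18 (not isolated)
Conditions: CH3C≡CMgBr, THF, 0 °C; then aq. NH4Cl
Reagents that add atoms: 1-propynylmagnesium bromide, CC#C[Mg]Br
Why: Weinreb ketone synthesis, in which the stable tetrahedral magnesium chelate prevents over-addition and releases the ynone only on work-up, so no conjugate addition to the ynone can occur.

Step 11
Reactants: 19 (6S,13E)-16-[2-(furan-3-yl)-1,3-dioxolan-2-yl]-6,14-dimethyl-10-methylidenehexadec-13-en-2-yn-4-one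
Product: 21 tert-butyl (4E,6S,13E)-16-[2-(furan-3-yl)-1,3-dioxolan-2-yl]-6,14-dimethyl-10-methylidenehexadeca-4,13-dien-2-yn-4-yl carbonate, via lithium E(O)-enolate 20 (not isolated)
Conditions: lithium 2,2,6,6-tetramethylpiperidide, LiBr, THF, −78 °C; then DMPU, Boc2O, −78 °C
Reagents that add atoms: di-tert-butyl dicarbonate, CC(C)(C)OC(=O)OC(=O)OC(C)(C)C
Why: kinetic enolisation through the closed six-membered transition state (Ireland model) should place the side chain trans to O–Li because the group on the carbonyl carbon is the slim, non-enolisable propynyl unit, and O-acylation of this E(O)-enolate with Boc2O in the presence of DMPU (enol carbonate formation) stores that geometry as the future C5=C6 bond.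

Step 12
Reactants: 21 tert-butyl (4E,6S,13E)-16-[2-(furan-3-yl)-1,3-dioxolan-2-yl]-6,14-dimethyl-10-methylidenehexadeca-4,13-dien-2-yn-4-yl carbonate
Product: 25 (5E)-5-[(2S,9E)-13-(furan-3-yl)-2,10-dimethyl-6-methylidene-13-oxotridec-9-en-1-ylidene]-4-hydroxy-3-methylfuran-2(5H)-one, via cyclic carbonate 22 (not isolated), via ammonium tetronate 23 (not isolated), via tetronic acid ketal 24 (not isolated)
Conditions: Ph3PAuNTf2 (2 mol %), toluene, rt; then THF, i-Pr2NEt, 4-(dimethylamino)pyridine (20 mol %), 0 °C → rt; then 1 M HCl, THF–H2O, rt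
Reagents that add atoms: water, O
Why: Proposed new method: cationic monovalent gold activates the alkyne of 21, the carbonate C=O oxygen adds anti at C4 (the alkyne carbon next to the enol carbon), and loss of 2-methylpropene with protodeauration gives the (4Z,5E)-bis(alkylidene) cyclic carbonate 22; DMAP then adds to the carbonate carbon C2 and expels O4 as a dienolate, whose methyl-bearing carbon C3 attacks the N-acylpyridinium carbon still held on O1, so that the furanone ring closes by the C2–C3 bond, DMAP leaves, the amine takes the acidic proton to give tetronate 23, and the HCl work-up protonates it and hydrolyses the dioxolane. The closest known reaction types are the gold-catalysed cyclisation of alkynyl tert-butyl carbonates to alkylidene cyclic carbonates and the Steglich rearrangement (DMAP-catalysed O-to-C carboxyl shift of enol carbonates), neither of which has been shown on an enol carbonate of an ynone or on a cyclic carbonate of two enols, where the shift becomes a ring transposition. The temporary dioxolanone closes 5-exo-dig (oxygen to C4), and the furanone closes by 5-(enolendo)-exo-trig acyl substitution at C2, the same mode as the Dieckmann closure of tetronic acids. No stereocentre is formed, the S centre is not acidic at any stage, and the E geometry of C5=C6 is carried over from 21 because O1 stays acylated from step 11 to the product. The selectivity needed is transfer of the carboxyl carbon to C3 and not to C6, the other enol carbon: C3 carries only a methyl group and, after the anti addition, an inward hydrogen, and its Z(O)-dienolate should be the better leaving group, whereas C6 carries the branched side chain turned inward, and return of a wrongly opened ion pair only regenerates 22. The 5-exo over 6-endo preference of the gold stage is secured by the five-membered transition state and by conjugation of the attacked alkyne carbon with the enol double bond.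

**Compound list**

1 | 6-methylhept-5-en-2-one | CC(=O)CCC=C(C)C | starting material
2 | lithium 6-methylhepta-1,5-dien-2-olate | C=C(CCC=C(C)C)O[Li] | intermediate (not isolated)
3 | 6-methylhepta-1,5-dien-2-yl trifluoromethanesulfonate | C=C(CCC=C(C)C)OS(=O)(=O)C(F)(F)F | intermediate
4 | (5E)-7-hydroxy-6-methylhepta-1,5-dien-2-yl trifluoromethanesulfonate | C=C(CC/C=C(\C)CO)OS(=O)(=O)C(F)(F)F | intermediate
5 | (5E)-7-bromo-6-methylhepta-1,5-dien-2-yl trifluoromethanesulfonate | C=C(CC/C=C(\C)CBr)OS(=O)(=O)C(F)(F)F | intermediate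
6 | 3-acetylfuran [1-(furan-3-yl)ethan-1-one] | CC(=O)c1ccoc1 | starting material
7 | lithium 1-(furan-3-yl)ethen-1-olate | C=C(O[Li])c1ccoc1 | intermediate (not isolated)
8 | (5E)-9-(furan-3-yl)-6-methyl-9-oxonona-1,5-dien-2-yl trifluoromethanesulfonate | C=C(CC/C=C(\C)CCC(=O)c1ccoc1)OS(=O)(=O)C(F)(F)F | intermediate
9 | (5E)-8-[2-(furan-3-yl)-1,3-dioxolan-2-yl]-6-methylocta-1,5-dien-2-yl trifluoromethanesulfonate | C=C(CC/C=C(\C)CCC1(OCCO1)c1ccoc1)OS(=O)(=O)C(F)(F)F | intermediate
10 | (S)-citronellic acid [(3S)-3,7-dimethyloct-6-enoic acid] | CC(C)=CCC[C@H](C)CC(=O)O | starting material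
11 | (3S)-1-(1H-imidazol-1-yl)-3,7-dimethyloct-6-en-1-one | CC(C)=CCC[C@H](C)CC(=O)n1ccnc1 | intermediate (not isolated)
12 | (3S)-N-methoxy-N,3,7-trimethyloct-6-enamide | CC(C)=CCC[C@H](C)CC(=O)N(C)OC | intermediate
13 | (3S)-N-methoxy-N,3-dimethyl-6-oxohexanamide | O=CCC[C@H](C)CC(=O)N(C)OC | intermediate (not isolated)
14 | (3S)-6-hydroxy-N-methoxy-N,3-dimethylhexanamide | OCCC[C@H](C)CC(=O)N(C)OC | intermediate
15 | (3S)-6-iodo-N-methoxy-N,3-dimethylhexanamide | ICCC[C@H](C)CC(=O)N(C)OC | intermediate
16 | {(4S)-6-[methoxy(methyl)amino]-4-methyl-6-oxohexyl}zinc iodide | I[Zn]CCC[C@H](C)CC(=O)N(C)OC | intermediate (not isolated)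
17 | (3S,10E)-13-[2-(furan-3-yl)-1,3-dioxolan-2-yl]-N-methoxy-N,3,11-trimethyl-7-methylidenetridec-10-enamide | C=C(CC/C=C(\C)CCC1(OCCO1)c1ccoc1)CCC[C@H](C)CC(=O)N(C)OC | intermediate
18 | bromomagnesium (6S,13E)-16-[2-(furan-3-yl)-1,3-dioxolan-2-yl]-4-[methoxy(methyl)amino]-6,14-dimethyl-10-methylidenehexadec-13-en-2-yn-4-olate (tetrahedral chelate) | C=C(CC/C=C(\C)CCC1(OCCO1)c1ccoc1)CCC[C@H](C)CC(O[Mg]Br)(C#CC)N(C)OC | intermediate (not isolated)
19 | (6S,13E)-16-[2-(furan-3-yl)-1,3-dioxolan-2-yl]-6,14-dimethyl-10-methylidenehexadec-13-en-2-yn-4-one | C=C(CC/C=C(\C)CCC1(OCCO1)c1ccoc1)CCC[C@H](C)CC(=O)C#CC | intermediate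
20 | lithium (4E,6S,13E)-16-[2-(furan-3-yl)-1,3-dioxolan-2-yl]-6,14-dimethyl-10-methylidenehexadeca-4,13-dien-2-yn-4-olate | C=C(CC/C=C(\C)CCC1(OCCO1)c1ccoc1)CCC[C@H](C)/C=C(/O[Li])C#CC | intermediate (not isolated)
21 | tert-butyl (4E,6S,13E)-16-[2-(furan-3-yl)-1,3-dioxolan-2-yl]-6,14-dimethyl-10-methylidenehexadeca-4,13-dien-2-yn-4-yl carbonate | C=C(CC/C=C(\C)CCC1(OCCO1)c1ccoc1)CCC[C@H](C)/C=C(/OC(=O)OC(C)(C)C)C#CC | intermediate
22 | (4Z,5E)-4-ethylidene-5-[(2S,9E)-12-[2-(furan-3-yl)-1,3-dioxolan-2-yl]-2,10-dimethyl-6-methylidenedodec-9-en-1-ylidene]-1,3-dioxolan-2-one | C=C(CC/C=C(\C)CCC1(OCCO1)c1ccoc1)CCC[C@H](C)/C=C1/OC(=O)O/C1=C\C | intermediate (not isolated)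
23 | N-ethyl-N,N-diisopropylammonium salt of tetronic acid 24 | C=C(CC/C=C(\C)CCC1(OCCO1)c1ccoc1)CCC[C@H](C)/C=C1/OC(=O)C(C)=C1[O-].CC[NH+](C(C)C)C(C)C | intermediate (not isolated)
24 | (5E)-5-[(2S,9E)-12-[2-(furan-3-yl)-1,3-dioxolan-2-yl]-2,10-dimethyl-6-methylidenedodec-9-en-1-ylidene]-4-hydroxy-3-methylfuran-2(5H)-one | C=C(CC/C=C(\C)CCC1(OCCO1)c1ccoc1)CCC[C@H](C)/C=C1/OC(=O)C(C)=C1O | intermediate (not isolated)
25 | (5E)-5-[(2S,9E)-13-(furan-3-yl)-2,10-dimethyl-6-methylidene-13-oxotridec-9-en-1-ylidene]-4-hydroxy-3-methylfuran-2(5H)-one | C=C(CC/C=C(\C)CCC(=O)c1ccoc1)CCC[C@H](C)/C=C1/OC(=O)C(C)=C1O | target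

**Step count**

Total: 12 steps. Longest linear sequence: 9 steps (steps 1–5 and 9–12, from 6-methylhept-5-en-2-one).

**Steps most likely to fail, with fallbacks**

Step 12 (Proposed new method). The acyl-transfer relay may stall because ionisation of the cyclic carbonate by DMAP is too slow, the carboxyl carbon may be delivered to the wrong enol carbon, or the gold stage may close in the 6-endo mode. The fallback uses known chemistry and sets out from ynone 19. Enolisation as in step 11 and trapping with phenyl chloroformate should give the (E)-enol phenyl carbonate, phenyl (4E,6S,13E)-16-[2-(furan-3-yl)-1,3-dioxolan-2-yl]-6,14-dimethyl-10-methylidenehexadeca-4,13-dien-2-yn-4-yl carbonate F1. Gold-catalysed Markovnikov hydration of its alkyne (Ph3PAuNTf2, wet 1,4-dioxane, the neighbouring carbonate C=O directing water to the carbon next to the enol carbon) should give the ethyl ketone, phenyl (4E,6S,13E)-16-[2-(furan-3-yl)-1,3-dioxolan-2-yl]-6,14-dimethyl-10-methylidene-3-oxohexadeca-4,13-dien-4-yl carbonate F2. Kinetic deprotonation of F2 at the ethyl CH2 with LiN(SiMe3)2 (THF, −78 °C) and Dieckmann-type attack of the enolate on the aryl carbonate closes the same C2–C3 bond with loss of phenoxide. After acidification this gives tetronic acid ketal 24, where the fallback comes back to the route; the same HCl treatment then gives 25.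

Step 11. The E(O) preference of the deprotonation may be eroded, or the lithium enolate may be acylated on carbon instead of oxygen. The fallback sets out from 19 and separates the two events. Deprotonation with lithium 2,2,6,6-tetramethylpiperidide in the presence of Me3SiCl (in situ quench, which traps the kinetic enolate before any equilibration) should give the silyl enol ether, trimethyl{[(4E,6S,13E)-16-[2-(furan-3-yl)-1,3-dioxolan-2-yl]-6,14-dimethyl-10-methylidenehexadeca-4,13-dien-2-yn-4-yl]oxy}silane F3. Its geometry can be checked and, if needed, enriched by chromatography on deactivated silica. Cleavage with MeLi (THF, 0 °C) regenerates amine-free lithium enolate 20, which is O-acylated with Boc2O and DMPU; the fallback comes back to the route at 21.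

Step 2. The allylic oxidation may over-oxidise to the enal, attack competing allylic positions or stop at low conversion. The fallback sets out from 3 and rebuilds the trisubstituted alkene. Chemoselective epoxidation of the trisubstituted alkene with mCPBA should give 4-(3,3-dimethyloxiran-2-yl)but-1-en-2-yl trifluoromethanesulfonate F4. Cleavage with H5IO6 gives 5-oxopent-1-en-2-yl trifluoromethanesulfonate F5. A Wittig reaction with ethyl 2-(triphenylphosphoranylidene)propanoate should give the E enoate, ethyl (2E)-2-methyl-6-{[(trifluoromethyl)sulfonyl]oxy}hepta-2,6-dienoate F6. Reduction with i-Bu2AlH (CH2Cl2, −78 °C) comes back to the route at 4.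

**Further compounds**

F1 | step 12 | phenyl (4E,6S,13E)-16-[2-(furan-3-yl)-1,3-dioxolan-2-yl]-6,14-dimethyl-10-methylidenehexadeca-4,13-dien-2-yn-4-yl carbonate | C=C(CC/C=C(\C)CCC1(OCCO1)c1ccoc1)CCC[C@H](C)/C=C(/OC(=O)Oc1ccccc1)C#CC
F2 | step 12 | phenyl (4E,6S,13E)-16-[2-(furan-3-yl)-1,3-dioxolan-2-yl]-6,14-dimethyl-10-methylidene-3-oxohexadeca-4,13-dien-4-yl carbonate | C=C(CC/C=C(\C)CCC1(OCCO1)c1ccoc1)CCC[C@H](C)/C=C(/OC(=O)Oc1ccccc1)C(=O)CC
F3 | step 11 | trimethyl{[(4E,6S,13E)-16-[2-(furan-3-yl)-1,3-dioxolan-2-yl]-6,14-dimethyl-10-methylidenehexadeca-4,13-dien-2-yn-4-yl]oxy}silane | C=C(CC/C=C(\C)CCC1(OCCO1)c1ccoc1)CCC[C@H](C)/C=C(/O[Si](C)(C)C)C#CC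
F4 | step 2 | 4-(3,3-dimethyloxiran-2-yl)but-1-en-2-yl trifluoromethanesulfonate | C=C(CCC1OC1(C)C)OS(=O)(=O)C(F)(F)F
F5 | step 2 | 5-oxopent-1-en-2-yl trifluoromethanesulfonate | C=C(CCC=O)OS(=O)(=O)C(F)(F)F
F6 | step 2 | ethyl (2E)-2-methyl-6-{[(trifluoromethyl)sulfonyl]oxy}hepta-2,6-dienoate | C=C(CC/C=C(\C)C(=O)OCC)OS(=O)(=O)C(F)(F)F
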